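**Retrosynthetic overview**
1. Target 9 ⇐ tetra-O-benzyl ether 8 by hydrogenolysis (last step).
2. 8 ⇐ bisphenol 2 + two ynethioates 6. Both pyranone rings are cut at O1–C2 and C4–C4a; the two aryl–O–vinyl C–O bonds are made first and fix the regiochemistry (free ortho-OH gives the 8-linked flavone unit, free para-OH gives the 6-linked unit).
3. 2 ⇐ ortho–para oxidative homocoupling of 3,5-bis(benzyloxy)phenol 1; 6 ⇐ 4-ethynylanisole 3 + S-ethyl chlorothioformate 4.
4. Ring order: the biaryl (both benzenoid rings) first, then both pyranone rings in one flask.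

Assumption: the SMILES has no stereodescriptor and the only stereogenic element is the hindered 6,8''-biaryl axis, so the compound is made as drawn, racemic about that axis.

**Step 1**
Reactants: 1 3,5-bis(benzyloxy)phenol (two molecules)
Product: 2 2',4,6,6'-tetrakis(benzyloxy)-[1,1'-biphenyl]-2,4'-diol
Conditions: Cr(salen)Cl (10 mol %; salen = N,N'-bis(3,5-di-tert-butylsalicylidene)cyclohexane-1,2-diamine dianion), O2 (1 atm), ClCH2CH2Cl, 80 °C
Reagents that add atoms: none
Why: Aerobic oxidative phenol homocoupling under salen–chromium catalysis; the para carbon is the most nucleophilic site of the free phenol and the ortho carbon the reactive site of the metal-bound phenoxyl, so the ortho–para dimer should dominate, as expected by analogy with 3,5-dimethoxyphenol.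

**Step 2**
Reactants: 3 1-ethynyl-4-methoxybenzene; 4 S-ethyl carbonochloridothioate
Product: 6 S-ethyl 3-(4-methoxyphenyl)prop-2-ynethioate, via lithium (4-methoxyphenyl)acetylide 5 (not isolated)
Conditions: n-BuLi, THF, −78 °C; then inverse addition to 4, THF, −78 °C
Reagents that add atoms: none
Why: Acylation of a lithium acetylide by a chlorothioformate (addition–elimination at the acyl chloride), with inverse addition at low temperature to prevent a second addition.

**Step 3**
Reactants: 2 2',4,6,6'-tetrakis(benzyloxy)-[1,1'-biphenyl]-2,4'-diol; 6 S-ethyl 3-(4-methoxyphenyl)prop-2-ynethioate (2.3 equiv)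
Product: 8 tetra-O-benzyl biflavone [5,5'',7,7''-tetrakis(benzyloxy)-4',4'''-dimethoxy-6,8''-biflavone], via bis(aryl vinyl ether) dithioester 7 (not isolated)
Conditions: Cs2CO3 (20 mol %), MeCN, 50 °C; evaporate; then AgOTf (2.6 equiv), NaHCO3 (6 equiv), 4 Å MS, CH2Cl2, 0 °C to rt
Reagents that add atoms: none
Why: Proposed new method: a Ruhemann-type flavone annulation under near-neutral conditions, in which base-catalysed oxa-Michael addition of both free phenols to the ynethioate forms the two O1–C2 bonds and so decides which oxygen becomes the ring oxygen of each unit, after which the thiophilic monovalent silver salt AgOTf removes ethanethiolate from each push–pull thioester to give an acylium ion (its ketene–oxocarbenium resonance form lets E and Z isomers converge) that acylates the ring carbon ortho to the new ether oxygen (the only free one in the ortho-hydroxy ring, either of two equivalent ones in the para-hydroxy ring) without touching the benzyl ethers; the closest known reaction types are the Ruhemann flavone synthesis (phenol plus arylpropiolate, then strong-acid ring closure) and Masamune-type thiophile-promoted acyl transfer from thioesters.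

**Step 4**
Reactants: 8 tetra-O-benzyl biflavone [5,5'',7,7''-tetrakis(benzyloxy)-4',4'''-dimethoxy-6,8''-biflavone]
Product: 9 5,7-dihydroxy-6-[5,7-dihydroxy-2-(4-methoxyphenyl)-4-oxo-4H-chromen-8-yl]-2-(4-methoxyphenyl)-4H-chromen-4-one (target, racemic about the axis)
Conditions: H2 (1 atm), Pd/C (10 wt %), THF/MeOH, rt
Reagents that add atoms: none
Why: Catalytic hydrogenolysis cleaves the four benzyl aryl ethers, while the flavone C2=C3 bonds, the two aryl methyl ethers and the biaryl bond survive at 1 atm and room temperature.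

**Compound list**
1 | 3,5-bis(benzyloxy)phenol | Oc1cc(OCc2ccccc2)cc(OCc2ccccc2)c1 | starting material
2 | 2',4,6,6'-tetrakis(benzyloxy)-[1,1'-biphenyl]-2,4'-diol | Oc1cc(OCc2ccccc2)cc(OCc2ccccc2)c1-c1c(OCc2ccccc2)cc(O)cc1OCc1ccccc1 | intermediate
3 | 1-ethynyl-4-methoxybenzene | C#Cc1ccc(OC)cc1 | starting material
4 | S-ethyl carbonochloridothioate | CCSC(=O)Cl | starting material
5 | lithium (4-methoxyphenyl)acetylide | [Li]C#Cc1ccc(OC)cc1 | intermediate
6 | S-ethyl 3-(4-methoxyphenyl)prop-2-ynethioate | CCSC(=O)C#Cc1ccc(OC)cc1 | intermediate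
7 | S,S'-diethyl (2Z,2'Z)-3,3'-{[2',4,6,6'-tetrakis(benzyloxy)-[1,1'-biphenyl]-2,4'-diyl]bis(oxy)}bis[3-(4-methoxyphenyl)prop-2-enethioate] (anti-addition isomer shown) | CCSC(=O)/C=C(\Oc1cc(OCc2ccccc2)cc(OCc2ccccc2)c1-c1c(OCc2ccccc2)cc(O/C(=C\C(=O)SCC)c2ccc(OC)cc2)cc1OCc1ccccc1)c1ccc(OC)cc1 | intermediate
8 | 5,7-bis(benzyloxy)-6-[5,7-bis(benzyloxy)-2-(4-methoxyphenyl)-4-oxo-4H-chromen-8-yl]-2-(4-methoxyphenyl)-4H-chromen-4-one (racemic about the axis) | COc1ccc(-c2cc(=O)c3c(OCc4ccccc4)c(-c4c(OCc5ccccc5)cc(OCc5ccccc5)c5c(=O)cc(-c6ccc(OC)cc6)oc45)c(OCc4ccccc4)cc3o2)cc1 | intermediate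
9 | 5,7-dihydroxy-6-[5,7-dihydroxy-2-(4-methoxyphenyl)-4-oxo-4H-chromen-8-yl]-2-(4-methoxyphenyl)-4H-chromen-4-one (6,8''-biacacetin; racemic about the axis) | COc1ccc(-c2cc(=O)c3c(O)c(-c4c(O)cc(O)c5c(=O)cc(-c6ccc(OC)cc6)oc45)c(O)cc3o2)cc1 | target

**Step count**
Total steps: 4. Longest linear sequence: 3 steps (1 → 2 → 8 → 9); step 2 is a one-step side branch.

**Three steps most likely to fail**

Step 3 (the proposed new step). Possible failures:
- acyl transfer from the thioester to phenoxide, followed by thia-Michael consumption of 6;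
- slow addition at the hindered ortho-hydroxyl;
- too weak thiophilic activation of the push–pull thioester.

The fallback uses known chemistry, sets out from 2 and comes back at 8. Compound 2 is heated with commercial ethyl 3-(4-methoxyphenyl)prop-2-ynoate (K2CO3, DMF, 90 °C; classical oxa-Michael of the Ruhemann synthesis) to give diethyl (2Z,2'Z)-3,3'-{[2',4,6,6'-tetrakis(benzyloxy)-[1,1'-biphenyl]-2,4'-diyl]bis(oxy)}bis[3-(4-methoxyphenyl)prop-2-enoate] F1. Saponification (LiOH, THF/MeOH/H2O, rt) gives the corresponding bis(prop-2-enoic acid) F2. Trifluoroacetic anhydride (CH2Cl2, 0 °C to rt) converts this into the bis(mixed trifluoroacetic anhydride) F3, which closes both rings by intramolecular Friedel–Crafts acylation to 8.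

Step 1. The dimerisation may give a mixture of ortho–ortho, ortho–para and para–para dimers plus oligomers. The fallback replaces oxidative coupling by a regiochemically fixed Suzuki–Miyaura coupling; it sets out from 1 and comes back at 2.
- Silylation of 1 (TIPSCl, imidazole, DMF) gives [3,5-bis(benzyloxy)phenoxy]tri(propan-2-yl)silane F4.
- Lithiation between the two benzyloxy groups (n-BuLi, THF, 0 °C) gives the aryllithium {2,6-bis(benzyloxy)-4-[tri(propan-2-yl)silyloxy]phenyl}lithium F5.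
- Quenching with 2-isopropoxy-4,4,5,5-tetramethyl-1,3,2-dioxaborolane gives 2-{2,6-bis(benzyloxy)-4-[tri(propan-2-yl)silyloxy]phenyl}-4,4,5,5-tetramethyl-1,3,2-dioxaborolane F6.
- Separately, amine-catalysed ortho-bromination of 1 (NBS, cat. i-Pr2NH, CH2Cl2, 0 °C) gives 2-bromo-3,5-bis(benzyloxy)phenol F7.
- Coupling of F6 with F7 (Pd(OAc)2, SPhos, K3PO4, toluene/H2O, 90 °C) gives 2',4,6,6'-tetrakis(benzyloxy)-4'-[tri(propan-2-yl)silyloxy]-[1,1'-biphenyl]-2-ol F8.
- TBAF (THF, 0 °C) returns 2.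

Step 4. Traces of sulfur or silver from step 3 can poison Pd/C, and long reaction times risk partial saturation of the C2=C3 bonds. The fallback sets out from 8 and comes back at 9 directly. It is a Lewis-acid debenzylation with a cation scavenger (BCl3, pentamethylbenzene, CH2Cl2, −78 °C), which leaves the aryl methyl ethers and the chromone double bonds alone; no new compound arises on this way (F0).

**Further compounds**
F1 | step 3 | diethyl (2Z,2'Z)-3,3'-{[2',4,6,6'-tetrakis(benzyloxy)-[1,1'-biphenyl]-2,4'-diyl]bis(oxy)}bis[3-(4-methoxyphenyl)prop-2-enoate] | CCOC(=O)/C=C(\Oc1cc(OCc2ccccc2)cc(OCc2ccccc2)c1-c1c(OCc2ccccc2)cc(O/C(=C\C(=O)OCC)c2ccc(OC)cc2)cc1OCc1ccccc1)c1ccc(OC)cc1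
F2 | step 3 | (2Z,2'Z)-3,3'-{[2',4,6,6'-tetrakis(benzyloxy)-[1,1'-biphenyl]-2,4'-diyl]bis(oxy)}bis[3-(4-methoxyphenyl)prop-2-enoic acid] | OC(=O)/C=C(\Oc1cc(OCc2ccccc2)cc(OCc2ccccc2)c1-c1c(OCc2ccccc2)cc(O/C(=C\C(=O)O)c2ccc(OC)cc2)cc1OCc1ccccc1)c1ccc(OC)cc1
F3 | step 3 | bis(mixed trifluoroacetic anhydride) of F2 | FC(F)(F)C(=O)OC(=O)/C=C(\Oc1cc(OCc2ccccc2)cc(OCc2ccccc2)c1-c1c(OCc2ccccc2)cc(O/C(=C\C(=O)OC(=O)C(F)(F)F)c2ccc(OC)cc2)cc1OCc1ccccc1)c1ccc(OC)cc1
F4 | step 1 | [3,5-bis(benzyloxy)phenoxy]tri(propan-2-yl)silane | CC(C)[Si](Oc1cc(OCc2ccccc2)cc(OCc2ccccc2)c1)(C(C)C)C(C)C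
F5 | step 1 | {2,6-bis(benzyloxy)-4-[tri(propan-2-yl)silyloxy]phenyl}lithium | CC(C)[Si](Oc1cc(OCc2ccccc2)c([Li])c(OCc2ccccc2)c1)(C(C)C)C(C)C
F6 | step 1 | 2-{2,6-bis(benzyloxy)-4-[tri(propan-2-yl)silyloxy]phenyl}-4,4,5,5-tetramethyl-1,3,2-dioxaborolane | CC(C)[Si](Oc1cc(OCc2ccccc2)c(B2OC(C)(C)C(C)(C)O2)c(OCc2ccccc2)c1)(C(C)C)C(C)C
F7 | step 1 | 2-bromo-3,5-bis(benzyloxy)phenol | Oc1cc(OCc2ccccc2)cc(OCc2ccccc2)c1Br
F8 | step 1 | 2',4,6,6'-tetrakis(benzyloxy)-4'-[tri(propan-2-yl)silyloxy]-[1,1'-biphenyl]-2-ol | Oc1cc(OCc2ccccc2)cc(OCc2ccccc2)c1-c1c(OCc2ccccc2)cc(O[Si](C(C)C)(C(C)C)C(C)C)cc1OCc1ccccc1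
F0 | step 4 | none | none
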